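(The numbers in the tables come from a simulation for substances that don't exist; the scatter is artificial.)

Start from the leftover: what remains of each hand of substrate is the first thing to ask of this flask.

in all of them: left-handed substrate 0.25 M; right-handed substrate 0.25 M; impurity 3.2 mM
- Tuesday's: partner 0.75 M; precatalyst 3.4 mM; run made earlier
- Monday's: partner 0.75 M; precatalyst 7.5 mM; run made earlier
- flask: partner 0.750 M; precatalyst 5.0 mM; time 10 d

- Tuesday's (time / d: left-handed product / %, right-handed product / %, left-handed substrate / %): 2.50: 41, 3, 15; 5.00: 50, 6, 6; 8.00: 53, 9, 3; 10.0: 52, 10, 3
- Monday's (time / d: left-handed product / %, right-handed product / %, left-handed substrate / %): 2.50: 39, 4, 13; 5.00: 51, 6, 3; 8.00: 55, 12, 10; 10.0: 57, 11, 7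

(each reading ± 2 percentage points)

- partner is single-handed; left-handed substrate and right-handed substrate are mirror images of each other, charged as a racemate, each of them at the stated concentration
- an excess is below zero if the other one leads
- the handed part of partner does not stay in what it makes, so the products of the two hands are mirror images too

1. left-handed product and right-handed product together, in percent of the left-handed substrate and right-handed substrate charged together, at 10 d
2. excess of left-handed product over right-handed product in the product at 10 d
3. whether the exchange between left-handed substrate and right-handed substrate keeps pace with the reaction: how far the product's excess at 10 d gets from its value without exchange to its value with instant exchange (above 80% keeps pace, below 20% hardly takes part, else lags behind)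

*Which number do you take from the runs?* The selectivity factor s, the logarithm of the fraction of left-handed substrate remaining divided by the same logarithm for right-handed substrate. Both hands meet the same c(partner) over the same time, so time drops out, provided nothing crosses between the hands. Each hand is half the charge, so Tuesday's reading at 5.00 d, with 6% left-handed substrate and 6% right-handed product, gives s = 16.6.

*How firm is that?* Not very: one scatter on the right-handed product moves it between 12.2 and 25.4.

*What does s give?* With instant exchange, the excess is (s − 1)/(s + 1), or 88.6%. Without exchange, if x is the fraction of left-handed substrate remaining, the right-handed fraction is x^(1/s). Tuesday's leftover at 10.0 d then gives a product excess without exchange of 71.5%.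

*But Monday's left-handed substrate climbs from 3% to 10%. Why use Tuesday's leftover?* The flask's precatalyst, 5.0 mM, lies nearer Tuesday's 3.4 mM than Monday's 7.5 mM, so that is the run I reckon from. My own mark for "hardly takes part" is then an excess below 74.9%.

The forecast gives a yield of 63% (60% to 67%) and an excess of 68% (63% to 73%), with the exchange: hardly takes part. Its no-exchange excess is about 66%, and mine is 71.5%. Its ground: “At 5.0 mM, onset should come around 7–9 d, so little exchange occurs by 10 d.”

The flask gives a yield of 60.4% and an excess of 67.4%. The exchange hardly takes part, getting 3.2% of the way.

    partner + left-handed substrate → left-handed product (k = 0.0400 /M/h)
    partner + right-handed substrate → right-handed product (k = 0.00180 /M/h)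
    left-handed substrate + racemization catalyst ⇌ right-handed substrate + racemization catalyst, rate k3*[racemization catalyst]*[left-handed substrate] forward; the back reaction follows from the equilibrium constant (k = 5.10 /M/h)
    racemization catalyst + impurity → spent catalyst (k = 1100 /M/h)
    partner + precatalyst → racemization catalyst + spent reagent (k = 0.0100 /M/h)

Put back into the flask, s takes the 3.5% of left-handed substrate remaining and returns 68.1% without exchange, beside the 67.4% found. The neighbouring flask is charged with 0.19 M partner, with the other charges and the time held. It keeps 44% of its left-handed substrate and 0.0128% of the catalyst charged as racemization catalyst. The same reckoning gives it 84.1%, and that flask shows 87.8%.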